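## Retrosynthetic overview

1. C2–C1′ bond, made last: rhodium-catalysed asymmetric 1,4-addition of ring B boronic acid 25 to chromone 27, which sets (2S).
2. C6–CH2 bond: palladium-catalysed Negishi coupling of the chiral alkylzinc iodide 26 with 6-bromochromone 10.
3. Side-chain stereocentre: a new palladium-catalysed enantioconvergent allyl–allyl coupling of racemic 2-isopropenyloxirane 15 with allylB(pin) 13, followed by cross-metathesis to install the prenyl end.
4. Ring order: ring A comes from resorcinol (third oxygen by iridium C–H borylation/oxidation), ring C is closed on it by ynone oxa-Michael cyclisation (10), and ring B (also from resorcinol) is attached last.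

Assumption: the sense of induction in steps 9 and 17 is assigned by analogy with the parent reactions and is checked on 18 (optical rotation opposite to natural (R)-(−)-lavandulol) and on 28 (circular dichroism); the mirror-image ligand is used if a check fails.

## Route

Step 1
Reactants: 1 resorcinol
Product: 2 1,3-bis(methoxymethoxy)benzene
Conditions: MOMCl (2.6 equiv), i-Pr2NEt (3 equiv), CH2Cl2, 0 °C to rt
Reagents that add atoms: chloromethyl methyl ether (COCCl)
Why: Williamson-type O-alkylation of both phenols by the reactive α-chloro ether gives the bis-acetal that later directs metalation.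

Step 2
Reactants: 2 1,3-bis(methoxymethoxy)benzene
Product: 4 2-bromo-1,3-bis(methoxymethoxy)benzene, via aryllithium 3 (not isolated)
Conditions: n-BuLi (1.1 equiv), THF, 0 °C, 1 h; BrCH2CH2Br, −78 °C to rt
Reagents that add atoms: 1,2-dibromoethane (BrCCBr)
Why: Directed ortho-metalation removes the proton between the two MOM ethers (most acidic, doubly coordinated), and the aryllithium is brominated by 1,2-dibromoethane with loss of ethene.

Step 3
Reactants: 4 2-bromo-1,3-bis(methoxymethoxy)benzene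
Product: 6 4-bromo-3,5-bis(methoxymethoxy)phenol, via arylboronate 5 (not isolated)
Conditions: [Ir(OMe)(cod)]2 (1.5 mol%), 4,4′-di-tert-butyl-2,2′-bipyridine (3 mol%), B2pin2 (0.6 equiv), THF, 80 °C; then 30% aq. H2O2, THF/H2O, 0 °C to rt
Reagents that add atoms: hydrogen peroxide (OO)
Why: Iridium-catalysed C–H borylation is sterically controlled and takes the only ring C–H with no ortho substituent (para to bromine, aryl bromides being tolerated), and oxidation of the C–B bond with retention gives the phenol.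

Step 4
Reactants: 6 4-bromo-3,5-bis(methoxymethoxy)phenol
Product: 7 3-bromo-6-hydroxy-2,4-bis(methoxymethoxy)benzaldehyde
Conditions: MgCl2 (2 equiv), Et3N (4 equiv), (CH2O)n (6 equiv), THF, 65 °C
Reagents that add atoms: paraformaldehyde, as formaldehyde (C=O)
Why: Magnesium-mediated ortho-formylation of phenols (Casnati–Skattebøl reaction) delivers formaldehyde ortho to the phenoxide and a second formaldehyde oxidises the benzylic alkoxide, and since the two ortho positions of 6 are equivalent only one aldehyde can form.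

Step 5
Reactants: 7 3-bromo-6-hydroxy-2,4-bis(methoxymethoxy)benzaldehyde
Product: 8 4-bromo-2-(1-hydroxyprop-2-yn-1-yl)-3,5-bis(methoxymethoxy)phenol (racemic carbinol)
Conditions: HC≡CMgBr (0.5 M in THF, 3 equiv), THF, 0 °C to rt; aq. NH4Cl
Reagents that add atoms: ethynylmagnesium bromide (C#C[Mg]Br)
Why: After deprotonation of the phenol, 1,2-addition of the small alkynyl Grignard reagent to the aldehyde gives the propargylic alcohol, whose racemic carbinol centre is removed in the next step.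

Step 6
Reactants: 8 4-bromo-2-(1-hydroxyprop-2-yn-1-yl)-3,5-bis(methoxymethoxy)phenol
Product: 10 6-bromo-5,7-bis(methoxymethoxy)-4H-chromen-4-one, via ynone 9 (not isolated)
Conditions: MnO2 (activated, 10 equiv), CH2Cl2, rt; filter; then K2CO3 (0.2 equiv), acetone, rt
Reagents that add atoms: none
Why: MnO2 oxidation of the benzylic propargylic alcohol gives a terminal ynone that closes ring C by base-catalysed intramolecular oxa-Michael addition (6-endo-dig) of the only free phenol, which fixes bromine at C6 between the two MOM ethers.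

Step 7
Reactants: 11 allyl bromide
Product: 13 2-allyl-4,4,5,5-tetramethyl-1,3,2-dioxaborolane, via allylmagnesium bromide 12 (not isolated)
Conditions: Mg turnings, Et2O, 0 °C; then i-PrOB(pin), −78 °C to rt; aq. NH4Cl
Reagents that add atoms: 2-isopropoxy-4,4,5,5-tetramethyl-1,3,2-dioxaborolane (CC(C)OB1OC(C)(C)C(C)(C)O1)
Why: Grignard formation followed by addition to the borate ester and loss of isopropoxide (transmetalation from magnesium to boron) gives the allylboronate.

Step 8
Reactants: 14 methacrolein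
Product: 15 rac-2-(prop-1-en-2-yl)oxirane
Conditions: Me3S+ I−, NaH, DMSO/THF, −5 °C to rt; product distilled from the mixture
Reagents that add atoms: trimethylsulfonium iodide (C[S+](C)C.[I-])
Why: Corey–Chaykovsky epoxidation, in which the unstabilised sulfonium ylide adds 1,2 to the enal and the betaine closes to the vinyl epoxide, gives the racemate that step 9 consumes in full.

Step 9
Reactants: 15 rac-2-(prop-1-en-2-yl)oxirane; 13 2-allyl-4,4,5,5-tetramethyl-1,3,2-dioxaborolane
Product: 17 (2S)-2-(prop-1-en-2-yl)pent-4-en-1-ol, via alkyl borate ester 16 (not isolated)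
Conditions: Pd2(dba)3 (2.5 mol%), (R)-2,2′-bis(di-2-furylphosphino)-6,6′-dimethoxy-1,1′-biphenyl (6 mol%), 13 (1.3 equiv), THF, 25 °C, 15 added slowly; then H2O
Reagents that add atoms: none
Why: Proposed new method: zerovalent palladium ionises racemic 15 to a zwitterionic 2-methyl-π-allyl complex whose alkoxide binds the boron of 13 and so hands the allyl group to palladium, the diastereomeric π-allyl complexes interconvert through the η1 form at the unsubstituted CH2 terminus faster than they couple (dynamic kinetic asymmetric transformation), and 3,3′-reductive elimination from the bis(η1-allyl)palladium held by the small-bite-angle chiral bisphosphine joins the substituted terminus to the allyl γ-carbon, which sets the (S) centre and leaves the isopropenyl group; the closest known reactions are the branch- and enantioselective palladium-catalysed allyl–allyl cross-coupling of allylic carbonates and chlorides with allylB(pin) and the dynamic kinetic asymmetric Tsuji–Trost substitution of racemic vinyl epoxides.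

Step 10
Reactants: 17 (2S)-2-(prop-1-en-2-yl)pent-4-en-1-ol
Product: 18 (2S)-5-methyl-2-(prop-1-en-2-yl)hex-4-en-1-ol ((S)-lavandulol)
Conditions: second-generation Grubbs catalyst (3 mol%), 2-methylbut-2-ene/CH2Cl2 1:1, 40 °C, sealed tube
Reagents that add atoms: 2-methylbut-2-ene (CC=C(C)C)
Why: Olefin cross-metathesis converts the monosubstituted terminal alkene into the trisubstituted prenyl alkene with excess 2-methylbut-2-ene while the hindered 1,1-disubstituted isopropenyl group does not react and the stereocentre is not touched.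

Step 11
Reactants: 18 (2S)-5-methyl-2-(prop-1-en-2-yl)hex-4-en-1-ol
Product: 19 (3S)-3-(iodomethyl)-2,6-dimethylhepta-1,5-diene
Conditions: PPh3, I2, imidazole, CH2Cl2, 0 °C to rt, dark
Reagents that add atoms: iodine (II)
Why: Appel-type iodination displaces the alkoxyphosphonium at the primary carbon by SN2, so the adjacent stereocentre is untouched.

Step 12
Reactants: 1 resorcinol
Product: 20 3-methoxyphenol
Conditions: MeI (1.0 equiv), K2CO3 (1.0 equiv), acetone, reflux; mono-ether separated by base extraction and distillation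
Reagents that add atoms: iodomethane (CI)
Why: Williamson monomethylation with one equivalent of MeI gives a statistical mixture from which the mono-ether is readily separated from the neutral diether and the water-soluble diol.

Step 13
Reactants: 20 3-methoxyphenol
Product: 21 (3-methoxyphenoxy)tri(propan-2-yl)silane
Conditions: i-Pr3SiCl, imidazole, DMF, rt
Reagents that add atoms: chlorotri(propan-2-yl)silane (CC(C)[Si](Cl)(C(C)C)C(C)C)
Why: Imidazole-promoted O-silylation installs a bulky silyl ether that steers the next bromination and survives the organolithium and rhodium steps.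

Step 14
Reactants: 21 (3-methoxyphenoxy)tri(propan-2-yl)silane
Product: 22 (4-bromo-3-methoxyphenoxy)tri(propan-2-yl)silane
Conditions: NBS (1.0 equiv), MeCN, 0 °C to rt, dark
Reagents that add atoms: N-bromosuccinimide (O=C1CCC(=O)N1Br)
Why: Electrophilic aromatic bromination goes to the position para to the silyloxy group and ortho to methoxy, because both doubly activated positions are electronically similar and the bulky silyl group shields its own ortho sites.

Step 15
Reactants: 22 (4-bromo-3-methoxyphenoxy)tri(propan-2-yl)silane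
Product: 25 {2-methoxy-4-[tri(propan-2-yl)silyloxy]phenyl}boronic acid, via aryllithium 23 (not isolated), via lithium aryltriisopropoxyborate 24 (not isolated)
Conditions: n-BuLi (1.1 equiv), THF, −78 °C; B(Oi-Pr)3 (1.5 equiv), −78 °C to rt; 1 M aq. HCl, 0 °C, 10 min
Reagents that add atoms: triisopropyl borate (CC(C)OB(OC(C)C)OC(C)C); water (O)
Why: Bromine–lithium exchange is faster than any ortho-metalation at −78 °C, and trapping with the borate ester followed by brief acid hydrolysis gives the boronic acid.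

Step 16
Reactants: 19 (3S)-3-(iodomethyl)-2,6-dimethylhepta-1,5-diene; 10 6-bromo-5,7-bis(methoxymethoxy)-4H-chromen-4-one
Product: 27 5,7-bis(methoxymethoxy)-6-[(2R)-5-methyl-2-(prop-1-en-2-yl)hex-4-en-1-yl]-4H-chromen-4-one, via alkylzinc iodide 26 (not isolated)
Conditions: Zn dust (activated), LiCl, THF, 40 °C; then 10, Pd(OAc)2 (3 mol%), SPhos (6 mol%), THF/NMP 2:1, 50 °C
Reagents that add atoms: none
Why: Negishi sp3–sp2 cross-coupling, in which zinc inserts into the primary C–I bond and the bulky electron-rich biarylphosphine lets oxidative addition into the di-ortho-alkoxy C–Br bond and reductive elimination outrun β-hydride elimination, carries the β-stereocentre over unchanged (its descriptor becomes R only because CH2Ar ranks below isopropenyl).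

Step 17
Reactants: 27 5,7-bis(methoxymethoxy)-6-[(2R)-5-methyl-2-(prop-1-en-2-yl)hex-4-en-1-yl]-4H-chromen-4-one; 25 {2-methoxy-4-[tri(propan-2-yl)silyloxy]phenyl}boronic acid
Product: 28 (2S)-2-{2-methoxy-4-[tri(propan-2-yl)silyloxy]phenyl}-5,7-bis(methoxymethoxy)-6-[(2R)-5-methyl-2-(prop-1-en-2-yl)hex-4-en-1-yl]-2,3-dihydro-4H-chromen-4-one
Conditions: [Rh(OH)(cod)]2 (2.5 mol%), (S)-2,2′-bis[bis(3,4,5-trifluorophenyl)phosphino]-6,6′-dimethoxy-1,1′-biphenyl (5.5 mol%), 25 (2.5 equiv), toluene/H2O 10:1, 40 °C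
Reagents that add atoms: none
Why: Rhodium-catalysed asymmetric 1,4-addition of an arylboronic acid (Hayashi–Miyaura reaction) inserts the chromone C2=C3 bond into the aryl–rhodium bond on the C2 Re face, as (S)-configured biaryl bisphosphines do with cyclic enones, and protonation of the rhodium enolate by water gives the (2S) flavanone.

Step 18
Reactants: 28 (2S)-2-{2-methoxy-4-[tri(propan-2-yl)silyloxy]phenyl}-5,7-bis(methoxymethoxy)-6-[(2R)-5-methyl-2-(prop-1-en-2-yl)hex-4-en-1-yl]-2,3-dihydro-4H-chromen-4-one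
Product: 30 (2S)-5,7-dihydroxy-2-(4-hydroxy-2-methoxyphenyl)-6-[(2R)-5-methyl-2-(prop-1-en-2-yl)hex-4-en-1-yl]-2,3-dihydro-4H-chromen-4-one (target), via silyl ether diol 29 (not isolated)
Conditions: HCl (1.5 M in MeOH/THF 3:1), 30 °C; NaHCO3, evaporate; then Bu4NF (1.2 equiv), AcOH (2 equiv), THF, 0 °C
Reagents that add atoms: none
Why: Acid-catalysed acetal exchange removes both MOM ethers while the silyl group keeps ring B less electron-rich, and acetic-acid-buffered fluoride then cleaves the aryl silyl ether without forming the phenoxide that would open the flavanone, so neither the alkenes nor the two stereocentres are disturbed.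

## Compound list

1 | resorcinol (benzene-1,3-diol) | Oc1cccc(O)c1 | starting material
2 | 1,3-bis(methoxymethoxy)benzene | COCOc1cccc(OCOC)c1 | intermediate
3 | [2,6-bis(methoxymethoxy)phenyl]lithium | [Li]c1c(OCOC)cccc1OCOC | intermediate
4 | 2-bromo-1,3-bis(methoxymethoxy)benzene | COCOc1cccc(OCOC)c1Br | intermediate
5 | 2-[4-bromo-3,5-bis(methoxymethoxy)phenyl]-4,4,5,5-tetramethyl-1,3,2-dioxaborolane | COCOc1cc(B2OC(C)(C)C(C)(C)O2)cc(OCOC)c1Br | intermediate
6 | 4-bromo-3,5-bis(methoxymethoxy)phenol | COCOc1cc(O)cc(OCOC)c1Br | intermediate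
7 | 3-bromo-6-hydroxy-2,4-bis(methoxymethoxy)benzaldehyde | O=Cc1c(O)cc(OCOC)c(Br)c1OCOC | intermediate
8 | 4-bromo-2-(1-hydroxyprop-2-yn-1-yl)-3,5-bis(methoxymethoxy)phenol (racemic) | C#CC(O)c1c(O)cc(OCOC)c(Br)c1OCOC | intermediate
9 | 1-[3-bromo-6-hydroxy-2,4-bis(methoxymethoxy)phenyl]prop-2-yn-1-one | C#CC(=O)c1c(O)cc(OCOC)c(Br)c1OCOC | intermediate
10 | 6-bromo-5,7-bis(methoxymethoxy)-4H-chromen-4-one | O=c1ccoc2cc(OCOC)c(Br)c(OCOC)c12 | intermediate
11 | allyl bromide (3-bromoprop-1-ene) | C=CCBr | starting material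
12 | allylmagnesium bromide | C=CC[Mg]Br | intermediate
13 | 2-allyl-4,4,5,5-tetramethyl-1,3,2-dioxaborolane (allylB(pin)) | C=CCB1OC(C)(C)C(C)(C)O1 | intermediate
14 | methacrolein (2-methylprop-2-enal) | C=C(C)C=O | starting material
15 | rac-2-(prop-1-en-2-yl)oxirane | C=C(C)C1CO1 | intermediate
16 | 4,4,5,5-tetramethyl-2-{[(2S)-2-(prop-1-en-2-yl)pent-4-en-1-yl]oxy}-1,3,2-dioxaborolane | C=C(C)[C@H](CC=C)COB1OC(C)(C)C(C)(C)O1 | intermediate
17 | (2S)-2-(prop-1-en-2-yl)pent-4-en-1-ol | C=C(C)[C@H](CC=C)CO | intermediate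
18 | (2S)-5-methyl-2-(prop-1-en-2-yl)hex-4-en-1-ol ((S)-lavandulol) | C=C(C)[C@H](CC=C(C)C)CO | intermediate
19 | (3S)-3-(iodomethyl)-2,6-dimethylhepta-1,5-diene | C=C(C)[C@H](CC=C(C)C)CI | intermediate
20 | 3-methoxyphenol | COc1cccc(O)c1 | intermediate
21 | (3-methoxyphenoxy)tri(propan-2-yl)silane | COc1cccc(O[Si](C(C)C)(C(C)C)C(C)C)c1 | intermediate
22 | (4-bromo-3-methoxyphenoxy)tri(propan-2-yl)silane | COc1cc(O[Si](C(C)C)(C(C)C)C(C)C)ccc1Br | intermediate
23 | {2-methoxy-4-[tri(propan-2-yl)silyloxy]phenyl}lithium | [Li]c1ccc(O[Si](C(C)C)(C(C)C)C(C)C)cc1OC | intermediate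
24 | lithium {2-methoxy-4-[tri(propan-2-yl)silyloxy]phenyl}tri(propan-2-yloxy)borate | [Li+].COc1cc(O[Si](C(C)C)(C(C)C)C(C)C)ccc1[B-](OC(C)C)(OC(C)C)OC(C)C | intermediate
25 | {2-methoxy-4-[tri(propan-2-yl)silyloxy]phenyl}boronic acid | COc1cc(O[Si](C(C)C)(C(C)C)C(C)C)ccc1B(O)O | intermediate
26 | [(2S)-5-methyl-2-(prop-1-en-2-yl)hex-4-en-1-yl]zinc iodide | C=C(C)[C@H](CC=C(C)C)C[Zn]I | intermediate
27 | 5,7-bis(methoxymethoxy)-6-[(2R)-5-methyl-2-(prop-1-en-2-yl)hex-4-en-1-yl]-4H-chromen-4-one | C=C(C)[C@H](CC=C(C)C)Cc1c(OCOC)cc2occc(=O)c2c1OCOC | intermediate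
28 | (2S)-2-{2-methoxy-4-[tri(propan-2-yl)silyloxy]phenyl}-5,7-bis(methoxymethoxy)-6-[(2R)-5-methyl-2-(prop-1-en-2-yl)hex-4-en-1-yl]-2,3-dihydro-4H-chromen-4-one | C=C(C)[C@H](CC=C(C)C)Cc1c(OCOC)cc2c(c1OCOC)C(=O)C[C@@H](c1ccc(O[Si](C(C)C)(C(C)C)C(C)C)cc1OC)O2 | intermediate
29 | (2S)-5,7-dihydroxy-2-{2-methoxy-4-[tri(propan-2-yl)silyloxy]phenyl}-6-[(2R)-5-methyl-2-(prop-1-en-2-yl)hex-4-en-1-yl]-2,3-dihydro-4H-chromen-4-one | C=C(C)[C@H](CC=C(C)C)Cc1c(O)cc2c(c1O)C(=O)C[C@@H](c1ccc(O[Si](C(C)C)(C(C)C)C(C)C)cc1OC)O2 | intermediate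
30 | (2S)-5,7-dihydroxy-2-(4-hydroxy-2-methoxyphenyl)-6-[(2R)-5-methyl-2-(prop-1-en-2-yl)hex-4-en-1-yl]-2,3-dihydro-4H-chromen-4-one | C=C(C)[C@H](CC=C(C)C)Cc1c(O)cc2c(c1O)C(=O)C[C@@H](c1ccc(O)cc1OC)O2 | target

## Step count and risks

Total steps: 18. Longest linear sequence: 9 steps (1, 2, 3, 4, 5, 6, 16, 17, 18).

**Step 9 (proposed new step).** It may give the linear 1,1′-coupled dienol, oligomers from alkoxide attack on the π-allyl complex, isomerisation of 15 to 2-methylbut-2-enal, or low enantioselectivity.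

The fallback uses a known auxiliary-controlled deconjugative alkylation. It sets out from 11 and comes back at 17. (4S)-4-Benzyl-1,3-oxazolidin-2-one is acylated with commercial 3-methylbut-2-enoyl chloride (Et3N, DMAP cat., CH2Cl2, 0 °C) to give (4S)-4-benzyl-3-(3-methylbut-2-enoyl)-1,3-oxazolidin-2-one F1. NaN(SiMe3)2 (THF, −78 °C) removes a γ-proton to give sodium (1Z)-1-[(4S)-4-benzyl-2-oxo-1,3-oxazolidin-3-yl]-3-methylbuta-1,3-dien-1-olate F2. Compound 11 alkylates F2 at the α-carbon on the face away from the benzyl group and gives (4S)-4-benzyl-3-[(2S)-2-(prop-1-en-2-yl)pent-4-enoyl]-1,3-oxazolidin-2-one F3. LiBH4 (Et2O, 1 equiv H2O, 0 °C) then releases 17 and the auxiliary.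

**Step 16.** Oxidative addition into the electron-rich, di-ortho-substituted C–Br bond may be slow. β-Hydride elimination from the alkylpalladium could give debrominated chromone or erode the β-stereocentre.

The fallback makes the aryl–CH2 bond by SN2 alkylation of an aryllithium before ring C exists. It sets out from 6 (with 19 as the electrophile) and comes back at 27. Phenol 6 is silylated (i-Pr3SiCl, imidazole, DMF) to (4-bromo-3,5-bis(methoxymethoxy)phenoxy)tri(propan-2-yl)silane F4. Bromine–lithium exchange (t-BuLi, 2.1 equiv, THF, −78 °C) gives {2,6-bis(methoxymethoxy)-4-[tri(propan-2-yl)silyloxy]phenyl}lithium F5. F5 is alkylated by 19 (THF/DMPU, −78 °C to rt) to {3,5-bis(methoxymethoxy)-4-[(2R)-5-methyl-2-(prop-1-en-2-yl)hex-4-en-1-yl]phenoxy}tri(propan-2-yl)silane F6. Bu4NF (THF, 0 °C) gives 3,5-bis(methoxymethoxy)-4-[(2R)-5-methyl-2-(prop-1-en-2-yl)hex-4-en-1-yl]phenol F7, whose two ortho positions are again equivalent. The conditions of steps 4 to 6 are then repeated: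
- MgCl2/Et3N/(CH2O)n gives 6-hydroxy-2,4-bis(methoxymethoxy)-3-[(2R)-5-methyl-2-(prop-1-en-2-yl)hex-4-en-1-yl]benzaldehyde F8.
- HC≡CMgBr gives 2-(1-hydroxyprop-2-yn-1-yl)-3,5-bis(methoxymethoxy)-4-[(2R)-5-methyl-2-(prop-1-en-2-yl)hex-4-en-1-yl]phenol F9.
- MnO2 gives 1-{6-hydroxy-2,4-bis(methoxymethoxy)-3-[(2R)-5-methyl-2-(prop-1-en-2-yl)hex-4-en-1-yl]phenyl}prop-2-yn-1-one F10, which K2CO3 in acetone cyclises to 27.

**Step 17.** The ortho-methoxy, electron-rich boronic acid may protodeboronate faster than it adds to the hindered 5-alkoxychromone, or the enantioselectivity may be low.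

The fallback gives up catalyst control at C2 and separates epimers. It sets out from 27 (aryl donor 23, made from 22 as in step 15) and comes back at 28. Aryllithium 23 is transmetalated with MgBr2·OEt2 (THF, −78 to 0 °C) to {2-methoxy-4-[tri(propan-2-yl)silyloxy]phenyl}magnesium bromide F11. Copper-catalysed conjugate addition of F11 to 27 (CuBr·SMe2 10 mol%, Me3SiCl, THF, −40 °C) gives trimethyl({2-{2-methoxy-4-[tri(propan-2-yl)silyloxy]phenyl}-5,7-bis(methoxymethoxy)-6-[(2R)-5-methyl-2-(prop-1-en-2-yl)hex-4-en-1-yl]-2H-chromen-4-yl}oxy)silane F12 as both C2 epimers. Mild aqueous hydrolysis gives 28 together with (2R)-2-{2-methoxy-4-[tri(propan-2-yl)silyloxy]phenyl}-5,7-bis(methoxymethoxy)-6-[(2R)-5-methyl-2-(prop-1-en-2-yl)hex-4-en-1-yl]-2,3-dihydro-4H-chromen-4-one F13. The two epimers are separated by preparative HPLC on an amylose tris(3,5-dimethylphenylcarbamate) phase. F13 can be re-equilibrated at C2 with base and separated again.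

Further compounds
F1 | step 9 | (4S)-4-benzyl-3-(3-methylbut-2-enoyl)-1,3-oxazolidin-2-one | O=C1OC[C@H](Cc2ccccc2)N1C(=O)C=C(C)C
F2 | step 9 | sodium (1Z)-1-[(4S)-4-benzyl-2-oxo-1,3-oxazolidin-3-yl]-3-methylbuta-1,3-dien-1-olate | [Na+].[O-]/C(=C\C(C)=C)N1C(=O)OC[C@@H]1Cc1ccccc1
F3 | step 9 | (4S)-4-benzyl-3-[(2S)-2-(prop-1-en-2-yl)pent-4-enoyl]-1,3-oxazolidin-2-one | O=C1OC[C@H](Cc2ccccc2)N1C(=O)[C@@H](CC=C)C(C)=C
F4 | step 16 | (4-bromo-3,5-bis(methoxymethoxy)phenoxy)tri(propan-2-yl)silane | COCOc1cc(O[Si](C(C)C)(C(C)C)C(C)C)cc(OCOC)c1Br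
F5 | step 16 | {2,6-bis(methoxymethoxy)-4-[tri(propan-2-yl)silyloxy]phenyl}lithium | [Li]c1c(OCOC)cc(O[Si](C(C)C)(C(C)C)C(C)C)cc1OCOC
F6 | step 16 | {3,5-bis(methoxymethoxy)-4-[(2R)-5-methyl-2-(prop-1-en-2-yl)hex-4-en-1-yl]phenoxy}tri(propan-2-yl)silane | C=C(C)[C@H](CC=C(C)C)Cc1c(OCOC)cc(O[Si](C(C)C)(C(C)C)C(C)C)cc1OCOC
F7 | step 16 | 3,5-bis(methoxymethoxy)-4-[(2R)-5-methyl-2-(prop-1-en-2-yl)hex-4-en-1-yl]phenol | C=C(C)[C@H](CC=C(C)C)Cc1c(OCOC)cc(O)cc1OCOC
F8 | step 16 | 6-hydroxy-2,4-bis(methoxymethoxy)-3-[(2R)-5-methyl-2-(prop-1-en-2-yl)hex-4-en-1-yl]benzaldehyde | C=C(C)[C@H](CC=C(C)C)Cc1c(OCOC)cc(O)c(C=O)c1OCOC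
F9 | step 16 | 2-(1-hydroxyprop-2-yn-1-yl)-3,5-bis(methoxymethoxy)-4-[(2R)-5-methyl-2-(prop-1-en-2-yl)hex-4-en-1-yl]phenol | C=C(C)[C@H](CC=C(C)C)Cc1c(OCOC)cc(O)c(C(O)C#C)c1OCOC
F10 | step 16 | 1-{6-hydroxy-2,4-bis(methoxymethoxy)-3-[(2R)-5-methyl-2-(prop-1-en-2-yl)hex-4-en-1-yl]phenyl}prop-2-yn-1-one | C=C(C)[C@H](CC=C(C)C)Cc1c(OCOC)cc(O)c(C(=O)C#C)c1OCOC
F11 | step 17 | {2-methoxy-4-[tri(propan-2-yl)silyloxy]phenyl}magnesium bromide | Br[Mg]c1ccc(O[Si](C(C)C)(C(C)C)C(C)C)cc1OC
F12 | step 17 | trimethyl({2-{2-methoxy-4-[tri(propan-2-yl)silyloxy]phenyl}-5,7-bis(methoxymethoxy)-6-[(2R)-5-methyl-2-(prop-1-en-2-yl)hex-4-en-1-yl]-2H-chromen-4-yl}oxy)silane (both C2 epimers) | C=C(C)[C@H](CC=C(C)C)Cc1c(OCOC)cc2c(c1OCOC)C(O[Si](C)(C)C)=CC(c1ccc(O[Si](C(C)C)(C(C)C)C(C)C)cc1OC)O2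
F13 | step 17 | (2R)-2-{2-methoxy-4-[tri(propan-2-yl)silyloxy]phenyl}-5,7-bis(methoxymethoxy)-6-[(2R)-5-methyl-2-(prop-1-en-2-yl)hex-4-en-1-yl]-2,3-dihydro-4H-chromen-4-one | C=C(C)[C@H](CC=C(C)C)Cc1c(OCOC)cc2c(c1OCOC)C(=O)C[C@H](c1ccc(O[Si](C(C)C)(C(C)C)C(C)C)cc1OC)O2
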